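The vessel is closed, stirred and isothermal, with the gas held. A single-handed free catalyst acts on a racemate of the two substrates.

all flasks: left-handed substrate 0.050 M; right-handed substrate 0.050 M; gas 25 mM (held)

|  | free catalyst | remark | time |
|---|---|---|---|
| gamma | 1.7 mM | run made earlier |  |
| delta | 2.6 mM | run made earlier |  |
| west | 1.2 mM |  | 15 h |
| south-west | 1.2 mM |  | 10 h |

| run | time / h | right-handed substrate / % | left-handed substrate / % |
|---|---|---|---|
| gamma | 1.33 | 47.4 | 46.2 |
| gamma | 2.50 | 49.1 | 47.2 |
| gamma | 4.00 | 47.9 | 45.5 |
| gamma | 8.00 | 43.5 | 39.5 |
| gamma | 15.0 | 34.8 | 31.0 |
| delta | 1.33 | 49.1 | 47.1 |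
| delta | 4.00 | 48.3 | 45.2 |
| delta | 8.00 | 41.0 | 36.9 |
| delta | 10.0 | 37.6 | 35.3 |
| delta | 15.0 | 33.6 | 29.2 |

(each reading ± 1 percentage point)

1. the flask that ends with the higher excess of right-handed substrate over left-handed substrate among what is left of the two, or "neither" when 2 percentage points or less lies between them (west / south-west / neither)
2. excess of right-handed substrate over left-handed substrate among what is left of the two at the end, west
3. excess of right-handed substrate over left-handed substrate among what is left of the two at the end, south-west

- free catalyst is single-handed; left-handed substrate and right-handed substrate are mirror images of each other, charged as a racemate, each of them at the stated concentration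
- the earlier runs were read with a standard deviation of 1 percentage point
- at the start none of the gas is in solution
- an excess is the difference of the two amounts in percent of their sum
- an excess is below zero if the other one leads

In gamma and delta, [right-handed substrate] − [left-handed substrate] climbs and then stands roughly flat from 8.00 h, while both substrates keep falling. I read that as a steady state: the drain on the left-handed substrate is answered by a supply. The gap should then follow the rate of loss, and in their ratio time drops out. I call this ratio the lag: the standing gap divided by the share of the charge lost per hour. The two runs give it independently, with the loss taken from 4.00 h to 15.0 h: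

gamma: 3.9 percentage points / 0.0251 h⁻¹ = 1.55 h

delta: 3.6 points / 0.0279 h⁻¹ = 1.29 h

With 1 point of scatter on each reading, these agree, so I carry the mean, 1.42 h, the lag.

The runs part on loss per catalyst: from gamma to delta the catalyst rises 1.53 times, the loss 1.11 times. That figure is the one that cheats, so I keep gamma's loss for 1.2 mM.

gap = lag × loss = 3.6 points

west, over what gamma keeps at 15.0 h: 5.42%

south-west, over what delta keeps at 10.0 h: 4.89%

The forecast says neither, with 5% and 4.3%: “Later loss is essentially unselective”. My two numbers stand higher, with the same verdict.

The flasks give neither, with 3.55% for west and 3.11% for south-west.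

    free catalyst + left-handed substrate ⇌ catalyst intermediate A (K = 63.0 M⁻¹, k = 2200 M⁻¹ h⁻¹)
    free catalyst + right-handed substrate ⇌ catalyst intermediate B (K = 8.50 M⁻¹, k = 11000 M⁻¹ h⁻¹)
    reagent + catalyst intermediate A → free catalyst + left-handed product (k = 470 M⁻¹ h⁻¹)
    reagent + catalyst intermediate B → free catalyst + right-handed product (k = 150 M⁻¹ h⁻¹)
    left-handed substrate ⇌ right-handed substrate (k = 0.370 h⁻¹)
    gas ⇌ reagent, rate k6*(csat - [reagent]) (kL = 0.120 h⁻¹)
    2 reagent → homo dimer (k = 3.20 M⁻¹ h⁻¹)

West's products grow at 0.0208 h⁻¹ in its second half, and the lag turns that into 4.14%, still above 3.55%. The supply is the interconversion of the two substrates, which runs net from right-handed to left-handed substrate while right-handed substrate leads, as it does in west at 15.0 h with 36.9% against 34.4%: without it, west ends at 33.5% instead of 3.55%, the largest single effect. South-west read at 2.5 h has made product at 0.00999 h⁻¹, so the lag gives 1.47%; the computed excess is 1.42%.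

The runs were generated by integration on assumed constants; the scatter is artificial.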